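The numbers in the tables are calculated for substances that don't exist; noise was put on by code.

In a one-step world, reagent meets starting material and gives product at once, so the rate follows reagent at order 1, and charging reagent twice over multiplies the rate by 2. At the opposite extreme, the step that reagent enters runs far ahead of a slower step, which gives order 0 and factor 1. The real flask lies between these ends, and the readings show which one it is near.

| setting | cedar | elm | oak | flask |
|---|---|---|---|---|
| starting material | 0.30 M | 0.30 M | 0.30 M | 0.30 M |
| reagent | 0.90 M | 0.90 M | 1.4 M | 0.900 M |
| free catalyst | 1.3 mM | 1.3 mM | 1.3 mM | 1.3 mM |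
| second catalyst | 0.60 mM | 0.60 mM | 0.60 mM | 0.60 mM |
| added ligand | 0.49 mM | 2 mM | 0.99 mM | 0.99 mM |
| remark | run made earlier | run made earlier | run made earlier |  |

| run | time / min | product / % | starting material / % |
|---|---|---|---|
| cedar | 8.00 | 1 | 85 |
| cedar | 12.0 | 2 | 80 |
| cedar | 20.0 | 1 | 72 |
| cedar | 30.0 | 6 | 59 |
| cedar | 50.0 | 6 | 49 |
| cedar | 80.0 | 8 | 43 |
| cedar | 120 | 16 | 35 |
| elm | 8.00 | 1 | 95 |
| elm | 12.0 | 0 | 98 |
| elm | 20.0 | 1 | 97 |
| elm | 30.0 | 0 | 93 |
| elm | 50.0 | 0 | 89 |
| elm | 80.0 | 4 | 85 |
| elm | 120 | 5 | 77 |
| oak | 8.00 | 0 | 95 |
| oak | 15.0 | 0 | 83 |
| oak | 30.0 | 5 | 75 |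
| oak | 60.0 | 4 | 60 |
| oak | 120 | 20 | 43 |

(standard deviation of a reading: 2 percentage points)

- "the catalyst" is free catalyst with its forms; second catalyst is a second catalyst
- no earlier run changes the charge of free catalyst; that part of a forecast is a guess

* apparent order in reagent when 5.0% of the starting material are converted (percent change of the rate of making product for one percent more reagent charged)
* apparent order in free catalyst when 5.0% of the starting material are converted (percent change of the rate of making product for one percent more free catalyst charged)
* factor on the rate of making product when 5.0% of the starting material are converted if reagent is charged twice over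

In the cedar, elm and oak runs, starting material disappears ahead of product, which leaves a gap in the fractions of the charge. Between 60.0 min and 120 min of the oak run, product climbs from 4% to 20% while the gap averages 36.5%. I therefore define the pickup constant, the fraction of the gap turned into product per minute and per molar reagent, and read it as 8.70 × 10⁻⁵ M⁻¹ s⁻¹. Dividing by reagent assumes the first extreme for this step.

At the flask's reagent this reading gives 0.00470 min⁻¹. Taking the gap at 5.0% conversion as the whole conversion, the pickup is 2.35 × 10⁻⁴ min⁻¹. The oak run, which has the flask's added ligand but more reagent, shows in its first reading the gap filling at 0.00625 min⁻¹, about 26.6 times as fast as that estimated pickup. The filling is far ahead, so, taking reagent to enter the pickup as assumed above, I commit to a reagent order near 1, a factor near 2 and a rate of 0.00423 M h⁻¹. While the filling stays this far ahead, the gap at fixed conversion should barely move with the speed of filling, so I guess a catalyst order near 0.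

The forecast gives 0.7, 0.1 and 1.6, reasoning “So the catalyst order is near zero”. It differs from my reckoning mainly on reagent.

The flask gives 0.98, 0.032 and 1.96.

    starting material + free catalyst ⇌ free catalyst + open intermediate (K = 1.70, k = 0.388 M⁻¹ s⁻¹)
    second catalyst + open intermediate ⇌ catalyst intermediate (K = 3.10 M⁻¹, k = 27.0 M⁻¹ s⁻¹)
    reagent + catalyst intermediate → second catalyst + product (k = 0.0538 M⁻¹ s⁻¹)
    free catalyst + added ligand ⇌ idle complex, settled at all times (K = 16800 M⁻¹)

The flask's rate of making product at 5.0% conversion is 0.00455 M h⁻¹, against my 0.00423 M h⁻¹ from the pickup constant. On the elm run, with 2 mM of added ligand, the same constant predicts 4.77% of product made between 50.0 min and 120 min, while the readings go from 0% to 5%. The undoing of catalyst intermediate into second catalyst and open intermediate is the largest single effect on the reagent order of the flask, which is 0.98 with that undoing and 0.76 without it.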